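**Retrosynthetic overview**
1. Target 24 comes from the (P)-N-oxide 23 by N–O deoxygenation; the axis is not touched.
2. 23 comes from biaryl ketoxime 17 and acetyl sulfoxonium ylide 21 by a new atroposelective trivalent-rhodium C–H acylmethylation/annulation. This step builds the pyridine ring (C4a–C4 and C3–N bonds) and fixes the C5–C1′ axis by dynamic kinetic resolution.
3. 17 comes from ketone 16, made by Suzuki–Miyaura coupling of naphthylboronic acid 13 with bromoacetophenone 15 (three ortho substituents, axis still labile).
4. 13 comes from bromide 10, from 1,8-dimethoxy-3-methylnaphthalene 9, from naphthol 8, made by anionic annulation of the ortho-methallyl benzamide 7 (directed ortho metalation of amide 3).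
5. Ring order: second naphthalene ring, then the biaryl bond, then the pyridine ring of the isoquinoline last.

**Assumption:** the target SMILES has no stereocentre and cannot encode the only stereo element, the tetra-ortho-substituted C5–C1′ axis. I take "single enantiomer" to mean one atropisomer and target (P): viewed along C5→C1′, the shorter turn from C6 (OMe-bearing) to C8a′ is clockwise. The mirror-image catalyst in step 11 would give (M).

**Step 1**
Reactants: 1 2-methoxybenzoyl chloride; 2 diethylamine
Product: 3 N,N-diethyl-2-methoxybenzamide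
Conditions: aq. NaOH (2 M), CH2Cl2, 0 °C → rt
Reagents that add atoms: none
Why: Schotten–Baumann acylation of a secondary amine by an acid chloride is fast and clean, and no stereo element is involved.

**Step 2**
Reactants: 3 N,N-diethyl-2-methoxybenzamide; 4 3-bromo-2-methylprop-1-ene
Product: 7 N,N-diethyl-2-methoxy-6-(2-methylprop-2-en-1-yl)benzamide, via aryllithium 5 (not isolated), via arylmagnesium bromide 6 (not isolated)
Conditions: s-BuLi, TMEDA, THF, −78 °C; MgBr2·OEt2; then 4, −78 °C → rt; aq. NH4Cl
Reagents that add atoms: none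
Why: Directed ortho metalation, in which the tertiary amide outranks OMe as director so lithiation occurs at C6; transmetalation to magnesium gives clean allylation, and the symmetrical methallyl unit gives the same product by SN2 or SN2′.

**Step 3**
Reactants: 7 N,N-diethyl-2-methoxy-6-(2-methylprop-2-en-1-yl)benzamide
Product: 8 8-methoxy-3-methylnaphthalen-1-ol
Conditions: LiN(iPr)2 (2.5 equiv), THF, −78 °C → rt; then 1 M HCl
Reagents that add atoms: none
Why: Anionic ring annulation of an ortho-allyl benzamide: the benzylic/allylic anion attacks the amide carbonyl through its terminal carbon, diethylamide leaves, and the ketone tautomerises to the naphthol.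

**Step 4**
Reactants: 8 8-methoxy-3-methylnaphthalen-1-ol
Product: 9 1,8-dimethoxy-3-methylnaphthalene
Conditions: MeI, K2CO3, DMF, 50 °C
Reagents that add atoms: iodomethane CI
Why: Williamson ether synthesis on the only acidic site of the molecule.

**Step 5**
Reactants: 9 1,8-dimethoxy-3-methylnaphthalene
Product: 10 1-bromo-4,5-dimethoxy-2-methylnaphthalene
Conditions: NBS (1.0 equiv), MeCN, 0 °C → rt
Reagents that add atoms: N-bromosuccinimide O=C1CCC(=O)N1Br
Why: Electrophilic aromatic substitution at the position para to a methoxy group and ortho to the methyl group, which is expected to be the most electron-rich site (the other para position lacks the methyl activation).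

**Step 6**
Reactants: 10 1-bromo-4,5-dimethoxy-2-methylnaphthalene
Product: 13 (4,5-dimethoxy-2-methylnaphthalen-1-yl)boronic acid, via naphthyllithium 11 (not isolated), via lithium aryl(trimethoxy)borate 12 (not isolated)
Conditions: n-BuLi, THF, −78 °C; B(OMe)3, −78 °C → rt; then 1 M HCl
Reagents that add atoms: trimethyl borate COB(OC)OC; water O
Why: Bromine–lithium exchange, borate trapping and hydrolysis is the standard route to hindered 2-methyl-1-naphthylboronic acids.

**Step 7**
Reactants: 14 1-(2,4-dimethoxyphenyl)ethan-1-one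
Product: 15 1-(5-bromo-2,4-dimethoxyphenyl)ethan-1-one
Conditions: NBS (1.05 equiv), MeCN, rt
Reagents that add atoms: N-bromosuccinimide O=C1CCC(=O)N1Br
Why: Electrophilic aromatic substitution at C5, which is para to one methoxy and ortho to the other; C3 is flanked by two methoxy groups and C6 is deactivated by the acetyl group.

**Step 8**
Reactants: 13 (4,5-dimethoxy-2-methylnaphthalen-1-yl)boronic acid; 15 1-(5-bromo-2,4-dimethoxyphenyl)ethan-1-one
Product: 16 1-[5-(4,5-dimethoxy-2-methylnaphthalen-1-yl)-2,4-dimethoxyphenyl]ethan-1-one (racemic, axis configurationally labile)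
Conditions: Pd(OAc)2 (3 mol%), SPhos (6 mol%), K3PO4, toluene/H2O 10:1, 100 °C
Reagents that add atoms: none
Why: Suzuki–Miyaura coupling with a bulky dialkylbiarylphosphine copes with three ortho substituents; the axis is not yet fixed, so no stereocontrol is needed here.

**Step 9**
Reactants: 16 1-[5-(4,5-dimethoxy-2-methylnaphthalen-1-yl)-2,4-dimethoxyphenyl]ethan-1-one
Product: 17 (1E)-1-[5-(4,5-dimethoxy-2-methylnaphthalen-1-yl)-2,4-dimethoxyphenyl]ethan-1-one oxime
Conditions: NH2OH·HCl, NaOAc, EtOH/H2O, 80 °C
Reagents that add atoms: hydroxylamine hydrochloride Cl.NO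
Why: Oxime condensation gives the thermodynamically favoured E isomer (OH anti to the aryl group), which points the nitrogen lone pair at the one free ortho C–H.

**Step 10**
Reactants: 18 trimethylsulfoxonium iodide; 19 acetyl chloride
Product: 21 1-[dimethyl(oxo)-λ6-sulfanylidene]propan-2-one, via dimethylsulfoxonium methylide 20 (not isolated)
Conditions: 18 (3 equiv), KOtBu (3 equiv), THF, reflux; then 19 (1 equiv), 0 °C → rt
Reagents that add atoms: none
Why: Corey–Chaykovsky ylide generation followed by C-acylation, with a second equivalent of methylide acting as base to give the stabilised keto ylide.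

**Step 11**
Reactants: 17 (1E)-1-[5-(4,5-dimethoxy-2-methylnaphthalen-1-yl)-2,4-dimethoxyphenyl]ethan-1-one oxime; 21 1-[dimethyl(oxo)-λ6-sulfanylidene]propan-2-one
Product: 23 (P)-5-(4,5-dimethoxy-2-methylnaphthalen-1-yl)-6,8-dimethoxy-1,3-dimethylisoquinoline 2-oxide, via ortho-acetonyl oxime 22 (not isolated)
Conditions: [Cp^xRhI2]2 (2.5 mol%, the enantiomer that delivers atropisomer 23; Cp^x = η5-cyclopentadienyl fused through two CH2 groups to the 2,2′-positions of 3,3′-dimethoxy-1,1′-binaphthyl), AgSbF6 (10 mol%), NaOAc (20 mol%), PivOH (1 equiv), 21 (1.5 equiv), ClCH2CH2Cl, 80 °C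
Reagents that add atoms: none
Why: Proposed new method: oxime-directed, carboxylate-assisted and reversible C–H rhodation at the only free ortho position (next to the biaryl carbon) gives two diastereomeric five-membered rhodacycles in which the chiral Cp^x wall faces either the methyl edge or the benzo edge of the perpendicular naphthyl group; these equilibrate through protodemetalation and thermal rotation of the tri-ortho-substituted axis of 17 (estimated barrier about 24–27 kcal/mol, fast at 80 °C), and the better-fitting one captures the ylide, loses DMSO to a rhodium carbene and undergoes migratory insertion, which installs the fourth ortho substituent and locks the axis (dynamic kinetic resolution); the oxime nitrogen then condenses with the new ketone to the aromatic N-oxide. The closest known reactions are the achiral Cp*-rhodium annulation of aryl ketoximes with diazo ketones or sulfoxonium ylides to isoquinoline N-oxides and chiral-Cp rhodium C–H functionalisation of labile biaryls by dynamic kinetic resolution. The sense of induction is assigned by ECD or X-ray.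

**Step 12**
Reactants: 23 (P)-5-(4,5-dimethoxy-2-methylnaphthalen-1-yl)-6,8-dimethoxy-1,3-dimethylisoquinoline 2-oxide
Product: 24 (P)-5-(4,5-dimethoxy-2-methylnaphthalen-1-yl)-6,8-dimethoxy-1,3-dimethylisoquinoline
Conditions: B2pin2 (1.5 equiv), MeCN, 70 °C
Reagents that add atoms: none
Why: Deoxygenation of a heteroaromatic N-oxide by oxygen transfer to the diboron reagent is mild and chemoselective, and the tetra-ortho-substituted axis does not rotate at this temperature.

**Compound list**
1 | 2-methoxybenzoyl chloride | COc1ccccc1C(Cl)=O | starting material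
2 | diethylamine | CCNCC | starting material
3 | N,N-diethyl-2-methoxybenzamide | CCN(CC)C(=O)c1ccccc1OC | intermediate
4 | 3-bromo-2-methylprop-1-ene | CC(=C)CBr | starting material
5 | [2-(diethylcarbamoyl)-3-methoxyphenyl]lithium | CCN(CC)C(=O)c1c([Li])cccc1OC | intermediate
6 | [2-(diethylcarbamoyl)-3-methoxyphenyl]magnesium bromide | CCN(CC)C(=O)c1c([Mg]Br)cccc1OC | intermediate
7 | N,N-diethyl-2-methoxy-6-(2-methylprop-2-en-1-yl)benzamide | CCN(CC)C(=O)c1c(CC(C)=C)cccc1OC | intermediate
8 | 8-methoxy-3-methylnaphthalen-1-ol | COc1cccc2cc(C)cc(O)c12 | intermediate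
9 | 1,8-dimethoxy-3-methylnaphthalene | COc1cc(C)cc2cccc(OC)c12 | intermediate
10 | 1-bromo-4,5-dimethoxy-2-methylnaphthalene | COc1cc(C)c(Br)c2cccc(OC)c12 | intermediate
11 | (4,5-dimethoxy-2-methylnaphthalen-1-yl)lithium | COc1cc(C)c([Li])c2cccc(OC)c12 | intermediate
12 | lithium (4,5-dimethoxy-2-methylnaphthalen-1-yl)trimethoxyborate | [Li+].COc1cc(C)c([B-](OC)(OC)OC)c2cccc(OC)c12 | intermediate
13 | (4,5-dimethoxy-2-methylnaphthalen-1-yl)boronic acid | COc1cc(C)c(B(O)O)c2cccc(OC)c12 | intermediate
14 | 1-(2,4-dimethoxyphenyl)ethan-1-one | CC(=O)c1ccc(OC)cc1OC | starting material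
15 | 1-(5-bromo-2,4-dimethoxyphenyl)ethan-1-one | CC(=O)c1cc(Br)c(OC)cc1OC | intermediate
16 | 1-[5-(4,5-dimethoxy-2-methylnaphthalen-1-yl)-2,4-dimethoxyphenyl]ethan-1-one (racemic, labile axis) | CC(=O)c1cc(-c2c(C)cc(OC)c3c(OC)cccc23)c(OC)cc1OC | intermediate
17 | (1E)-1-[5-(4,5-dimethoxy-2-methylnaphthalen-1-yl)-2,4-dimethoxyphenyl]ethan-1-one oxime (racemic, labile axis) | C/C(=N\O)c1cc(-c2c(C)cc(OC)c3c(OC)cccc23)c(OC)cc1OC | intermediate
18 | trimethylsulfoxonium iodide | C[S+](C)(C)=O.[I-] | starting material
19 | acetyl chloride | CC(Cl)=O | starting material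
20 | dimethylsulfoxonium methylide | [CH2-][S+](C)(C)=O | intermediate
21 | 1-[dimethyl(oxo)-λ6-sulfanylidene]propan-2-one | CC(=O)C=S(C)(C)=O | intermediate
22 | (P)-(1E)-1-[3-(4,5-dimethoxy-2-methylnaphthalen-1-yl)-4,6-dimethoxy-2-(2-oxopropyl)phenyl]ethan-1-one oxime | C/C(=N\O)c1c(CC(C)=O)c(-c2c(C)cc(OC)c3c(OC)cccc23)c(OC)cc1OC | intermediate
23 | (P)-5-(4,5-dimethoxy-2-methylnaphthalen-1-yl)-6,8-dimethoxy-1,3-dimethylisoquinoline 2-oxide | COc1cc(OC)c2c(C)[n+]([O-])c(C)cc2c1-c1c(C)cc(OC)c2c(OC)cccc12 | intermediate
24 | (P)-5-(4,5-dimethoxy-2-methylnaphthalen-1-yl)-6,8-dimethoxy-1,3-dimethylisoquinoline | COc1cc(OC)c2c(C)nc(C)cc2c1-c1c(C)cc(OC)c2c(OC)cccc12 | target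

**Step count and risks**
Total steps: 12. Longest linear sequence: 10 steps (1, 2, 3, 4, 5, 6, 8, 9, 11, 12).

Most likely to fail:

Step 11 (the proposed new reaction). The C–H bond lies next to the bulky naphthyl group, racemisation of 17 may be too slow for a dynamic process, and the sense and level of induction are unproven. The fallback uses known chemistry, sets out from boronic acid 13 and comes back at target 24. Purchased 1-(3,5-dimethoxyphenyl)propan-2-one (COc1cc(OC)cc(CC(C)=O)c1) is treated with Ac2O and HBF4·OEt2 (Friedel–Crafts acylation ortho to the side chain, then cyclodehydration) to give 6,8-dimethoxy-1,3-dimethyl-2-benzopyrylium tetrafluoroborate F3. Aqueous NH3 in EtOH exchanges ring oxygen for nitrogen to give 6,8-dimethoxy-1,3-dimethylisoquinoline F4. Br2 in AcOH brominates the position para to the 8-methoxy group to give 5-bromo-6,8-dimethoxy-1,3-dimethylisoquinoline F5. Suzuki–Miyaura coupling of F5 with 13 (Pd(OAc)2, SPhos, K3PO4, toluene/H2O, 110 °C) gives racemic 5-(4,5-dimethoxy-2-methylnaphthalen-1-yl)-6,8-dimethoxy-1,3-dimethylisoquinoline F6. Preparative HPLC on a cellulose tris(3,5-dimethylphenylcarbamate) phase separates the stable atropisomers, and the (P)-enantiomer is 24.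

Step 5 (regioselectivity of bromination between the two methoxy-bearing rings). The fallback sets out from naphthol 8 and comes back at bromide 10. The free naphthol, whose hydroxylated ring is far more activated than the anisole ring, is brominated para to OH with NBS (1.0 equiv, MeCN, −20 °C) to give 4-bromo-8-methoxy-3-methylnaphthalen-1-ol F1. O-methylation (MeI, K2CO3, DMF) then gives 10.

Step 8 (hindered coupling; the electron-rich 2-methyl-1-naphthylboronic acid may protodeboronate). The fallback sets out from bromide 10 and comes back at ketone 16. Bromine–lithium exchange (n-BuLi, THF, −78 °C) gives naphthyllithium 11, and ZnCl2 converts it to (4,5-dimethoxy-2-methylnaphthalen-1-yl)zinc chloride F2. Negishi coupling of F2 with 15 (Pd(OAc)2, SPhos, THF, 60 °C) gives 16; the organozinc tolerates the methyl ketone and cannot protodeboronate.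

**Further compounds**
F1 | step 5 | 4-bromo-8-methoxy-3-methylnaphthalen-1-ol | COc1cccc2c(Br)c(C)cc(O)c12
F2 | step 8 | (4,5-dimethoxy-2-methylnaphthalen-1-yl)zinc chloride | COc1cc(C)c([Zn]Cl)c2cccc(OC)c12
F3 | step 11 | 6,8-dimethoxy-1,3-dimethyl-2-benzopyrylium tetrafluoroborate | COc1cc(OC)c2c(C)[o+]c(C)cc2c1.F[B-](F)(F)F
F4 | step 11 | 6,8-dimethoxy-1,3-dimethylisoquinoline | COc1cc(OC)c2c(C)nc(C)cc2c1
F5 | step 11 | 5-bromo-6,8-dimethoxy-1,3-dimethylisoquinoline | COc1cc(OC)c2c(C)nc(C)cc2c1Br
F6 | step 11 | racemic 5-(4,5-dimethoxy-2-methylnaphthalen-1-yl)-6,8-dimethoxy-1,3-dimethylisoquinoline | COc1cc(OC)c2c(C)nc(C)cc2c1-c1c(C)cc(OC)c2c(OC)cccc12
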